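Set the free monomer charged against the initiator charged and elm gets 35.0, oak 136. Call this ratio the ceiling, C: the length a chain reaches if each initiator begins one chain and the whole charge of free monomer ends in chains. The average length (degree of polymerisation) is then C times s, where s is the share of the charged free monomer standing in chains. One chain per initiator is a guess, since the earlier runs do not show the number of chains.

the same everywhere: initiator 22 mM

| charge | free monomer | protic impurity | remark | time |
|---|---|---|---|---|
| violet | 1.1 M | 0.77 M | run made earlier |  |
| elm | 0.77 M | 0.770 M |  | 80 min |
| oak | 3.0 M | 0.770 M |  | 80 min |

violet run (percent of the free monomer charged)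

| time / min | monomer in chains / % |
|---|---|
| 5.00 | 3.4 |
| 6.00 | 6.9 |
| 10.0 | 6.7 |
| 15.0 | 6.8 |
| 25.0 | 12.4 |
| 40.0 | 18.5 |
| 60.0 | 23.0 |

(readings scatter by 1 percentage point)

- the average divides the monomer in chains by the number of chains begun, living and dead together
- the earlier runs do not show the number of chains; that part of a forecast is a guess

- which of the two ends with the longer chains by the average number of monomer units in a chain (chains begun, living or dead) ("neither" if they lie within 10%) (elm / oak / neither)
- average number of monomer units in a chain (chains begun, living or dead) at the end, elm
- average number of monomer units in a chain (chains begun, living or dead) at the end, oak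

The violet run gives s by two ways, each taking a steady first-order rate from one reading. The reading at 25.0 min gives 0.00530 min⁻¹, so s = 34.5% at 80 min. The reading at 60.0 min gives 0.00436 min⁻¹, so s = 29.4%. They part, so test the early way on the violet run: its rate puts 27.2% in chains at 60.0 min, but the reading there is 23.0%. That gap of 4.2 percentage points is larger than the scatter of 1 point, so the early way cheats, and I keep 29.4%.

Elm and oak have the initiator and impurity of the violet run, so I carry s over unchanged. My reckoning gives 10.3 for elm and 40.1 for oak. The forecast also says oak, but with 9 and 34, both lower than mine, on this ground: “Transfer to the large impurity excess could start extra chains, which is a guess, so I shade both lower.”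

The longer chains end in oak, with 8.32 for elm and 46.3 for oak. At 80.0 min, monomer in chains stands at 23.8% of the charge in elm and 33.9% in oak, so s is larger in oak and not the shared value I assumed. C times these two shares returns 8.32 and 46.3.

    free monomer + initiator → living end + monomer in chains (k = 0.0170 M⁻¹ s⁻¹)
    free monomer + living end → monomer in chains + living end, rate k2*[living end]*[free monomer] (k = 0.00500 M⁻¹ s⁻¹)
    protic impurity + free monomer → quenched substrate (k = 7.80 × 10⁻⁵ M⁻¹ s⁻¹)
    monomer in chains + living end → free monomer + living end, rate k4*[living end] as long as [monomer in chains] is above zero (k = 0.00130 s⁻¹)

Take elm again with 0.088 M of initiator: C drops to 8.75, and C times elm's share is 2.08. The computed length is 4.39, with 50.1% in chains at 80.0 min, and C times that share gives 4.39.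

(Readings and results are calculated with made-up constants; noise was put on by code.)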